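**Strategy.** Labdane numbering is used (C9 carbinol carbon, C10 angular carbon, C5 fusion CH, C8 the CHCH3 carbon). The plan exploits ring B as a cyclohexene retron whose C5–C10 edge is the fusion bond shared with ring A. An acyclic (2E,8E)-undeca-2,8,10-trienal, carrying the C2/C3 diol as silyl ethers and the C4 gem-dimethyl group in the tether, undergoes an intramolecular Diels–Alder reaction: diene C5=C6–C7=C8 and enal C9=C10 unite at C5–C10 and C8–C9, closing rings A and B together as the trans-decalin. The formyl group on C9 is a temporary activator; it is excised to the C9 ketone, which then takes C8 methylation, axial ethynylation and a B-alkyl Suzuki coupling.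

Key step: step 9

Remark: the target is read as 2α,3α-diol, 5α-H, 8α-CH3, 9β-OH (cis to the C10 methyl, side chain 9α), 10β-CH3, 13Z; α is the face opposite the C10 methyl, and carbons of acyclic precursors carry the labdane numbers they become.

**Step 1**
Reactants: 1 (S)-pantolactone
Product: 2 (3S)-3-(tert-butyldimethylsilyloxy)-4,4-dimethyloxolan-2-one
Conditions: TBSCl, imidazole, DMF, rt
Reagents that add atoms: tert-butyldimethylsilyl chloride, CC(C)(C)[Si](C)(C)Cl
Why: Imidazole-promoted silyl ether formation at the secondary alcohol; the chiral-pool stereocenter (later C3) is not touched.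

**Step 2**
Reactants: 2 silylated pantolactone
Product: 3 (2S)-2-(tert-butyldimethylsilyloxy)-4-hydroxy-N-methoxy-N,3,3-trimethylbutanamide
Conditions: MeNH(OMe)·HCl, Me3Al, CH2Cl2, 0 °C → rt
Reagents that add atoms: N,O-dimethylhydroxylamine hydrochloride, CNOC.Cl
Why: Weinreb aminolysis of the lactone by the aluminium amide frees the neopentyl alcohol (later C5) without touching the stereocenter; the hydroxy amide should be used at once to avoid relactonization.

**Step 3**
Reactants: 3 hydroxy Weinreb amide
Product: 4 (2S)-2-(tert-butyldimethylsilyloxy)-N-methoxy-N,3,3-trimethyl-4-oxobutanamide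
Conditions: Dess–Martin periodinane, CH2Cl2, rt
Reagents that add atoms: none
Why: Dess–Martin oxidation of the primary alcohol; the aldehyde has a quaternary α-carbon and can neither epimerize nor eliminate.

**Step 4**
Reactants: 4 aldehyde amide
Product: 5 (2S,4E)-2-(tert-butyldimethylsilyloxy)-N-methoxy-N,3,3-trimethylhepta-4,6-dienamide
Conditions: (EtO)2P(O)CH2CH=CH2, n-BuLi, THF, −78 °C; then 4, HMPA, −78 °C → rt
Reagents that add atoms: diethyl allylphosphonate, C=CCP(=O)(OCC)OCC
Why: Horner–Wadsworth–Emmons-type olefination with the α-lithiated allylphosphonate should give the (E)-1,3-diene from the hindered neopentyl aldehyde, which reacts far faster than the Weinreb amide at −78 °C.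

**Step 5**
Reactants: 5 diene Weinreb amide
Product: 6 (2S,4E)-2-(tert-butyldimethylsilyloxy)-3,3-dimethylhepta-4,6-dienal
Conditions: i-Bu2AlH, THF, −78 °C
Reagents that add atoms: none
Why: Hydride reduction of the Weinreb amide stops at the chelated hemiaminal, which releases the α-silyloxy aldehyde on work-up without epimerization.

**Step 6**
Reactants: 7 3-methylbut-2-enal (prenal)
Product: 8 (1E)-3-methyl-1-(trimethylsilyloxy)buta-1,3-diene
Conditions: TMSOTf, Et3N, Et2O, 0 °C
Reagents that add atoms: trimethylsilyl triflate, C[Si](C)(C)OS(=O)(=O)C(F)(F)F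
Why: Soft enolization of the enal through its γ-methyl group gives the silyl dienol ether (the Z isomer would serve equally).

**Step 7**
Reactants: 6 α-silyloxy dienal; 8 silyl dienol ether
Product: 9 (2E,5R,6S,8E)-6-(tert-butyldimethylsilyloxy)-5-hydroxy-3,7,7-trimethylundeca-2,8,10-trienal
Conditions: BF3·OEt2, CH2Cl2, −78 °C
Reagents that add atoms: none
Why: Vinylogous Mukaiyama aldol reaction at the γ-terminus of 8; with non-chelating BF3 the α-silyloxy aldehyde is attacked in the Felkin–Anh (Cornforth) sense, anti to the tert-alkyl group, which sets C2 anti (erythro) to C3, and the conjugated enal forms as the E isomer.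

**Step 8**
Reactants: 9 hydroxy trienal
Product: 10 (2E,5R,6S,8E)-5,6-bis(tert-butyldimethylsilyloxy)-3,7,7-trimethylundeca-2,8,10-trienal
Conditions: TBSOTf, 2,6-lutidine, CH2Cl2, −78 °C
Reagents that add atoms: tert-butyldimethylsilyl triflate, CC(C)(C)[Si](C)(C)OS(=O)(=O)C(F)(F)F
Why: Silyl triflate silylation of the secondary alcohol is much faster than enolization of the enal at −78 °C.

**Step 9**
Reactants: 10 bis-silyloxy trienal
Product: 11 trans-fused cycloadduct 9β-formyl-2α,3α-bis(tert-butyldimethylsilyloxy)-4,4,10β-trimethyl-5αH-octal-6-ene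
Conditions: Me2AlCl, CH2Cl2, −78 → −20 °C
Reagents that add atoms: none
Why: Me2AlCl binds the formyl oxygen and lowers the LUMO of the C9=C10 enal, which adds across the C5=C6–C7=C8 diene in a concerted, asynchronous [4+2] cycloaddition that forms C5–C10 and C8–C9 at once (Lewis-acid-promoted intramolecular Diels–Alder reaction of a 2,8,10-undecatrienal, a known route to trans-fused octalins). Ring A closes as the six-membered tether ring through a chair-like C10–C1–C2–C3–C4–C5 array, and ring B closes as the cyclohexene of the cycloaddition with the new alkene at C6=C7. The E enal holds the formyl group cis to the C10 methyl, so the endo transition state (formyl under the diene, tether exo) should give the trans fusion (10β-CH3, 5α-H) with a 9β-formyl group. The diene face is chosen by the erythro bis-silyloxy unit: the C2–O bond must be equatorial in the chair-like tether, because an axial C2–O would be 1,3-diaxial to both the axial C4 methyl and the C10 methyl, and this places the axial C3–O on the face of H5. The step needs endo over exo closure and one diene face; the Lewis acid and E geometry secure the first, the substrate the second, and C8 is left unsubstituted so that no 1,3-diaxial methyl pair builds up in the endo transition state. C9 is only a temporary stereocenter and is removed in step 11.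

**Step 10**
Reactants: 11 octalin aldehyde
Product: 12 9β-formyl-2α,3α-bis(tert-butyldimethylsilyloxy)-4,4,10β-trimethyl-5αH-decalin
Conditions: H2 (1 atm), Pd/C, EtOAc, rt
Reagents that add atoms: none
Why: Heterogeneous hydrogenation of the disubstituted C6=C7 alkene under neutral conditions, which should leave the hindered aldehyde and the silyl ethers intact.

**Step 11**
Reactants: 12 decalin aldehyde
Product: 13 2α,3α-bis(tert-butyldimethylsilyloxy)-4,4,10β-trimethyl-5αH-decalin-9-one
Conditions: O2 (1 atm), Cu(OAc)2 (cat.), 2,2'-bipyridine, DABCO, DMF, 60 °C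
Reagents that add atoms: dioxygen, O=O
Why: Copper-catalysed aerobic oxidative deformylation of an α-branched aldehyde: the enol is oxygenated at C9 and the α-hydroperoxy aldehyde fragments to the C9 ketone and formate, which deletes the temporary C9 stereocenter.

**Step 12**
Reactants: 13 C9 ketone
Product: 16 8α-methyl-2α,3α-bis(tert-butyldimethylsilyloxy)-4,4,10β-trimethyl-5αH-decalin-9-one, via lithium enolate 14 (not isolated), via C8-epimer mixture 15 (not isolated)
Conditions: LiN(i-Pr)2, THF, −78 °C; MeI, −78 → 0 °C; then NaOMe (cat.), MeOH, rt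
Reagents that add atoms: iodomethane, CI
Why: Enolate alkylation can occur only at C8 because C10 is quaternary, and base equilibration should place the C8 methyl equatorial (8α), away from the 1,3-diaxial C10 methyl.

**Step 13**
Reactants: 16 8α-methyl C9 ketone
Product: 17 9α-ethynyl-9β-hydroxy-8α-methyl-2α,3α-bis(tert-butyldimethylsilyloxy)-4,4,10β-trimethyl-5αH-decalin
Conditions: HC≡CMgBr (excess), THF, 0 → 40 °C; then H2O
Reagents that add atoms: ethynylmagnesium bromide, C#C[Mg]Br
Why: 1,2-Addition of the slim sp-hybridized acetylide should follow the axial trajectory on the α face, anti to the axial C10 methyl that blocks equatorial approach, giving the equatorial 9β-hydroxyl and axial 9α-carbon substituent, as for acetylide additions to 2,2,6-trialkylcyclohexanones.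

**Step 14**
Reactants: 17 ethynyl carbinol
Product: 18 9α-vinyl-9β-hydroxy-8α-methyl-2α,3α-bis(tert-butyldimethylsilyloxy)-4,4,10β-trimethyl-5αH-decalin
Conditions: H2 (1 atm), Pd/CaCO3 poisoned with Pb(OAc)2, quinoline, EtOAc, rt
Reagents that add atoms: none
Why: Lindlar semi-hydrogenation of the terminal alkyne stops at the vinyl group and affects no stereocenter.

**Step 15**
Reactants: 19 methyl but-2-ynoate
Product: 20 methyl (Z)-3-iodobut-2-enoate
Conditions: NaI, AcOH, 115 °C
Reagents that add atoms: sodium iodide, [Na+].[I-]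
Why: Conjugate addition of iodide to the ynoate followed by protonation is an anti hydroiodination and should give the Z β-iodo enoate.

**Step 16**
Reactants: 18 vinyl carbinol; 20 methyl (Z)-3-iodobut-2-enoate
Product: 22 methyl (13Z)-9β-hydroxy-2α,3α-bis(tert-butyldimethylsilyloxy)labd-13-en-15-oate, via B-alkyl-9-BBN adduct 21 (not isolated)
Conditions: 9-BBN, THF, rt → 50 °C; then 20, Pd(dppf)Cl2 (cat.), AsPh3, Cs2CO3, DMF/H2O, rt
Reagents that add atoms: none
Why: Anti-Markovnikov hydroboration of the monosubstituted alkene and B-alkyl Suzuki–Miyaura coupling with the Z iodoenoate, which proceeds with retention of alkene geometry and so fixes the 13Z configuration.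

**Step 17**
Reactants: 22 bis-silyl ether
Product: 23 methyl (13Z)-2α,3α,9β-trihydroxylabd-13-en-15-oate (target)
Conditions: HF·pyridine, pyridine, THF, 0 °C → rt
Reagents that add atoms: none
Why: Buffered fluoride cleavage of both silyl ethers under non-basic conditions, which should leave the tertiary alcohol, the methyl ester and the Z enoate unchanged.

**Compound list**

1 | (S)-pantolactone, (3S)-3-hydroxy-4,4-dimethyloxolan-2-one | O=C1OCC(C)(C)[C@@H]1O | starting material
2 | (3S)-3-(tert-butyldimethylsilyloxy)-4,4-dimethyloxolan-2-one | O=C1OCC(C)(C)[C@@H]1O[Si](C)(C)C(C)(C)C | intermediate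
3 | (2S)-2-(tert-butyldimethylsilyloxy)-4-hydroxy-N-methoxy-N,3,3-trimethylbutanamide | CON(C)C(=O)[C@@H](O[Si](C)(C)C(C)(C)C)C(C)(C)CO | intermediate
4 | (2S)-2-(tert-butyldimethylsilyloxy)-N-methoxy-N,3,3-trimethyl-4-oxobutanamide | CON(C)C(=O)[C@@H](O[Si](C)(C)C(C)(C)C)C(C)(C)C=O | intermediate
5 | (2S,4E)-2-(tert-butyldimethylsilyloxy)-N-methoxy-N,3,3-trimethylhepta-4,6-dienamide | CON(C)C(=O)[C@@H](O[Si](C)(C)C(C)(C)C)C(C)(C)/C=C/C=C | intermediate
6 | (2S,4E)-2-(tert-butyldimethylsilyloxy)-3,3-dimethylhepta-4,6-dienal | O=C[C@@H](O[Si](C)(C)C(C)(C)C)C(C)(C)/C=C/C=C | intermediate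
7 | 3-methylbut-2-enal (prenal) | CC(C)=CC=O | starting material
8 | (1E)-3-methyl-1-(trimethylsilyloxy)buta-1,3-diene | C=C(C)/C=C/O[Si](C)(C)C | intermediate
9 | (2E,5R,6S,8E)-6-(tert-butyldimethylsilyloxy)-5-hydroxy-3,7,7-trimethylundeca-2,8,10-trienal | C=C/C=C/C(C)(C)[C@H](O[Si](C)(C)C(C)(C)C)[C@H](O)C/C(C)=C/C=O | intermediate
10 | (2E,5R,6S,8E)-5,6-bis(tert-butyldimethylsilyloxy)-3,7,7-trimethylundeca-2,8,10-trienal | C=C/C=C/C(C)(C)[C@H](O[Si](C)(C)C(C)(C)C)[C@H](O[Si](C)(C)C(C)(C)C)C/C(C)=C/C=O | intermediate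
11 | 9β-formyl-2α,3α-bis(tert-butyldimethylsilyloxy)-4,4,10β-trimethyl-5αH-octal-6-ene (trans-fused) | O=C[C@H]1CC=C[C@H]2C(C)(C)[C@H](O[Si](C)(C)C(C)(C)C)[C@H](O[Si](C)(C)C(C)(C)C)C[C@@]21C | intermediate
12 | 9β-formyl-2α,3α-bis(tert-butyldimethylsilyloxy)-4,4,10β-trimethyl-5αH-decalin | O=C[C@H]1CCC[C@H]2C(C)(C)[C@H](O[Si](C)(C)C(C)(C)C)[C@H](O[Si](C)(C)C(C)(C)C)C[C@@]21C | intermediate
13 | 2α,3α-bis(tert-butyldimethylsilyloxy)-4,4,10β-trimethyl-5αH-decalin-9-one | O=C1CCC[C@H]2C(C)(C)[C@H](O[Si](C)(C)C(C)(C)C)[C@H](O[Si](C)(C)C(C)(C)C)C[C@@]21C | intermediate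
14 | lithium C8=C9 enolate of ketone 13 | [Li]OC1=CCC[C@H]2C(C)(C)[C@H](O[Si](C)(C)C(C)(C)C)[C@H](O[Si](C)(C)C(C)(C)C)C[C@@]21C | intermediate
15 | 8-methyl ketone as C8-epimer mixture | O=C1C(C)CC[C@H]2C(C)(C)[C@H](O[Si](C)(C)C(C)(C)C)[C@H](O[Si](C)(C)C(C)(C)C)C[C@@]21C | intermediate
16 | 8α-methyl-2α,3α-bis(tert-butyldimethylsilyloxy)-4,4,10β-trimethyl-5αH-decalin-9-one | O=C1[C@H](C)CC[C@H]2C(C)(C)[C@H](O[Si](C)(C)C(C)(C)C)[C@H](O[Si](C)(C)C(C)(C)C)C[C@@]21C | intermediate
17 | 9α-ethynyl-9β-hydroxy-8α-methyl-2α,3α-bis(tert-butyldimethylsilyloxy)-4,4,10β-trimethyl-5αH-decalin | C#C[C@]1(O)[C@H](C)CC[C@H]2C(C)(C)[C@H](O[Si](C)(C)C(C)(C)C)[C@H](O[Si](C)(C)C(C)(C)C)C[C@@]21C | intermediate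
18 | 9α-vinyl-9β-hydroxy-8α-methyl-2α,3α-bis(tert-butyldimethylsilyloxy)-4,4,10β-trimethyl-5αH-decalin | C=C[C@]1(O)[C@H](C)CC[C@H]2C(C)(C)[C@H](O[Si](C)(C)C(C)(C)C)[C@H](O[Si](C)(C)C(C)(C)C)C[C@@]21C | intermediate
19 | methyl but-2-ynoate | CC#CC(=O)OC | starting material
20 | methyl (Z)-3-iodobut-2-enoate | COC(=O)/C=C(/C)I | intermediate
21 | 9-[2-(9β-hydroxy-decalin-9α-yl)ethyl]-9-borabicyclo[3.3.1]nonane from 18 | C(C[C@]1(O)[C@H](C)CC[C@H]2C(C)(C)[C@H](O[Si](C)(C)C(C)(C)C)[C@H](O[Si](C)(C)C(C)(C)C)C[C@@]21C)B3C4CCCC3CCC4 | intermediate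
22 | methyl (13Z)-9β-hydroxy-2α,3α-bis(tert-butyldimethylsilyloxy)labd-13-en-15-oate | COC(=O)/C=C(/C)CC[C@]1(O)[C@H](C)CC[C@H]2C(C)(C)[C@H](O[Si](C)(C)C(C)(C)C)[C@H](O[Si](C)(C)C(C)(C)C)C[C@@]21C | intermediate
23 | methyl (13Z)-2α,3α,9β-trihydroxylabd-13-en-15-oate | COC(=O)/C=C(/C)CC[C@]1(O)[C@H](C)CC[C@H]2C(C)(C)[C@H](O)[C@H](O)C[C@@]21C | target

**Step count.** Total: 17 steps. Longest linear sequence: 15 steps (steps 1–5, 7–14, 16, 17).

**Steps most likely to fail**

Step 9. The β,β-disubstituted enal may cycloadd slowly, so that diene oligomerization or methyl transfer from aluminium competes, and exo closure could erode the trans-fusion selectivity. The fallback sets out from 10 and returns at 11. Aldehyde 10 is converted with 1,2-bis(trimethylsilyloxy)ethane and catalytic TMSOTf (CH2Cl2, −78 °C) into the dioxolane acetal F1. Catalytic TfOH then ionizes F1 to the 2-alkenyl-1,3-dioxolan-2-ylium ion, a far stronger dienophile, and the cationic (Gassman-type) intramolecular Diels–Alder reaction at −78 °C should give the trans-fused acetal cycloadduct F2. Mild hydrolysis (aqueous AcOH, THF) then gives 11.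

Step 13. The Grignard reagent may enolize the hindered ketone instead of adding, or equatorial attack may compete and lower facial selectivity. The fallback sets out from 16 and returns at 18, bypassing 17. Dimethylsulfonium methylide (Me3S+ I−, n-BuLi, THF, −10 °C) adds irreversibly along the axial trajectory to give the spiro-oxirane F3 (CH2 on the α face, O on the β face). An excess of the same ylide opens the oxirane at its CH2 carbon and expels dimethyl sulfide (one-carbon homologation of an epoxide to an allylic alcohol), giving vinyl carbinol 18 directly.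

Step 11. Enolization of the neopentyl-type aldehyde may be slow, so that aerobic over-oxidation to the carboxylic acid outruns C–C cleavage. The fallback sets out from 12 and returns at 13. Aldehyde 12 is converted (TMSOTf, Et3N, CH2Cl2, 0 °C) into the trimethylsilyl enol ether F4, and ozonolysis of its C9=C11 bond (O3, CH2Cl2, −78 °C; then Me2S) gives ketone 13.

**Further compounds**

F1 | step 9 | 2-[(1E,4R,5S,7E)-4,5-bis(tert-butyldimethylsilyloxy)-2,6,6-trimethyldeca-1,7,9-trienyl]-1,3-dioxolane | C=C/C=C/C(C)(C)[C@H](O[Si](C)(C)C(C)(C)C)[C@H](O[Si](C)(C)C(C)(C)C)C/C(C)=C/C1OCCO1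
F2 | step 9 | ethylene acetal of cycloadduct 11 (9β-(1,3-dioxolan-2-yl) octalin) | C1(OCCO1)[C@H]2CC=C[C@H]3C(C)(C)[C@H](O[Si](C)(C)C(C)(C)C)[C@H](O[Si](C)(C)C(C)(C)C)C[C@@]32C
F3 | step 13 | spiro-oxirane of ketone 16 (9β-O, 9α-CH2) | C1[C@]2(O1)[C@H](C)CC[C@H]3C(C)(C)[C@H](O[Si](C)(C)C(C)(C)C)[C@H](O[Si](C)(C)C(C)(C)C)C[C@@]32C
F4 | step 11 | trimethylsilyl enol ether of aldehyde 12 | C[Si](C)(C)OC=C1CCC[C@H]2C(C)(C)[C@H](O[Si](C)(C)C(C)(C)C)[C@H](O[Si](C)(C)C(C)(C)C)C[C@@]21C
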